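Slowness is what we look for first in a flask held for 5.0 h, but in the earlier runs target stands near its last reading at the first sample. In Saturday's run target reads 85.1% at 0.333 h and 85.1% at 4.00 h. In Sunday's run, with 0.1 mol% of free catalyst against 0.4 mol%, it reads 84.7% at 0.333 h and 86.7% at 4.00 h, a rise of 2 percentage points. The end point moves with the reagent instead: Friday's run, with 1.8 equiv of reagent and 0.2 mol% of free catalyst, a loading between those two, reads 100.1% at 2.00 h.

| flask | solid substrate | second substrate | reagent | free catalyst | remark | time |
|---|---|---|---|---|---|---|
| Sunday's | 24 mM | 2 equiv | 0.90 equiv | 0.1 mol% | run made earlier |  |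
| Saturday's | 24 mM | 2 equiv | 0.90 equiv | 0.4 mol% | run made earlier |  |
| Friday's | 24 mM | 2 equiv | 1.8 equiv | 0.2 mol% | run made earlier |  |
| flask | 24 mM | 2.00 equiv | 0.900 equiv | 0.2 mol% |  | 5.0 h |

| run | time / h | solid substrate / % | target / % | starting material / % |
|---|---|---|---|---|
| Sunday's | 0.333 | 0.3 | 84.7 | 15.3 |
| Sunday's | 1.00 | 0 | 86.1 | 13.7 |
| Sunday's | 2.00 | 0 | 85.1 | 13.3 |
| Sunday's | 3.00 | 0 | 86.5 | 13.4 |
| Sunday's | 4.00 | 0.6 | 86.7 | 14.0 |
| Saturday's | 0.333 | 0 | 85.1 | 13.8 |
| Saturday's | 0.667 | 0.1 | 85.0 | 14.7 |
| Saturday's | 1.00 | 0.6 | 85.5 | 15.5 |
| Saturday's | 2.00 | 0 | 85.5 | 15.3 |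
| Saturday's | 4.00 | 0 | 85.1 | 14.7 |
| Friday's | 0.333 | 0 | 99.6 | 0 |
| Friday's | 1.00 | 0 | 99.8 | 0.4 |
| Friday's | 2.00 | 0 | 100.1 | 0 |
| Friday's | 3.00 | 0.2 | 100.0 | 0 |
| Friday's | 4.00 | 0.6 | 99.4 | 0.2 |

(standard deviation of a reading: 0.5 percentage points)

- solid substrate is a solid; its amount is given per volume of the solution
- the numbers in the tables scatter by 0.5 percentage points (one standard deviation)
- at the start none of the solid substrate is in solution
- what has only dissolved of solid substrate counts as not reacted
- starting material means what is dissolved; the solid is not counted in it

* part of the solid substrate that has turned into other species by 5.0 h (what has only dissolved does not count)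
* target at 5.0 h, in percent of the solid substrate charged
* starting material at 5.0 h, in percent of the solid substrate charged

The bench rule for a limiting reagent says that one equivalent gives one of target, so 0.90 equiv should give 90.0%. Applied honestly, it overshoots. The readings of Sunday's and Saturday's runs average 85.5% target and 14.4% starting material, a gap of 4.5 points against a scatter of 0.5 points.

We suppose that the missing reagent went to second substrate. The zero of the scale is then the statistical case, in which reagent takes the substrates as they stand, so that 2 equiv of second substrate leaves target 33.3% of the reagent. Counting the gap as second substrate used, and dividing the logarithm of the fraction of starting material left by that of the fraction of second substrate left, we read 85.8 from these readings. This selectivity factor, how many times faster reagent goes to starting material than to second substrate at equal amounts, also gives the rule its border. By this reading, with second substrate near its charge, reagent divides evenly at 2.33% starting material, in percent of the solid substrate charged, and at 14.4% target still takes 86.0% of it.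

This flask has the charges of those two runs, with 0.2 mol% of free catalyst between theirs, so we commit to their 85.5% and 14.4%. The forecast, from the same readings, gives conversion 85.6%, target 85.5% and starting material 14.4%: “I expect the same plateau”.

The flask gives conversion 86.0%, target 85.9% and starting material 14.0%.

    second substrate + free catalyst ⇌ catalyst intermediate B (K = 14.0 L mol⁻¹, k = 41.0 L mol⁻¹ s⁻¹)
    starting material + free catalyst ⇌ catalyst intermediate A (K = 100 L mol⁻¹, k = 1600 L mol⁻¹ s⁻¹)
    solid substrate ⇌ starting material, rate k3*(cs3 - [starting material]) while solid is left; crystals form when [starting material] > cs3 (solubility = 21.0 mM, k = 0.0380 s⁻¹)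
    reagent + catalyst intermediate B → free catalyst + second product (k = 28.0 L mol⁻¹ s⁻¹)
    reagent + catalyst intermediate A → free catalyst + target (k = 540 L mol⁻¹ s⁻¹)

In this flask the solid went into solution with half of that turnover done by 0.349 min, and free catalyst took up starting material with half of that step's turnover done by 1.34 min, while reagent turned catalyst intermediate A into target, which stood at 85.6% after 0.250 h. At 0.500 h reagent stands at 0% of its charge, and over the second half of the time no substrate, intermediate or product moves by more than 0 points. Our factor, with 14.0% starting material left, puts 1.09 mM into second product in this flask, where 0.980 mM stands. In a neighbour flask with 0.360 equiv of reagent, with 64.9% starting material left, it gives 0.241 mM against 0.242 mM.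

The numbers in the tables stem from a simulated flask from invented constants; noise was put on by code.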